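## Structural features

The target joins two six-membered carbocycles through one sp3 methine, C7, which also carries an isopropyl group. Ring A is a fully substituted acylphloroglucinol (C1 bridge carbon, C2–OH, C3–CH3, C4–OH, C5–isobutyryl, C6–OH). Ring B is the enol of a 2,2,4,4-tetramethylcyclohexane-1,3,5-trione (C1′ bridge carbon, C2′ enol carbon, C3′ CMe2, C4′ ketone, C5′ CMe2, C6′ ketone).

C7 is the only stereocentre, S as drawn (ring B > ring A > isopropyl > H). No neighbouring centre can relay its configuration, so it must come from an external chiral source.

C7 lies between two vinylogous acids, so both C7–C1 and C7–C1′ are retro-Michael bonds. Ipso-protonation of ring A, or aryloxide-assisted expulsion of the ring B enolate, would flatten C7, which makes the centre sensitive to acid, base and heat. Other fragile points are acid-induced cyclodehydration of C2–OH or C6–OH onto ring B (xanthenone formation) and retro-Claisen cleavage of the two non-enolisable 1,3-diketone units of ring B by hard nucleophiles.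

The real difficulty is to create a congested, labile C7 in one absolute sense, and ring B with its two quaternary carbons, without exposing the finished triad to equilibrating conditions.

The feature exploited is this. C2′–C3′–C4′–C5′ with its four methyl groups is the skeleton of 8 cut at one ring bond. C1′–C6′(=O) is an acetate unit hanging on C7. The oxygen on C2 stands 1,6 to C6′, so a bond O(C2)–C6′ that is absent from the target folds C7 into a six-membered aryl lactone. In that lactone C7 is an ordinary, non-ionisable benzylic centre that can be set on a flat coumarin. The same lactone supplies both the nucleophilic carbon (C1′) and the activated acyl carbon (C6′) of ring B.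

## Logic of the disconnections

**14 to 13.** No skeletal bond is cut. The O–H bonds at C4 and C6 are traced back to O–CH2Ph bonds. The finished triad should not see acid or base, so the last step must be neutral. The gain is that two acidic phenols stay silent during the strongly basic key step. The demand is a group that falls under hydrogen at room temperature without touching the enol, the ketones or C7.

**13 to 7 and 8 (key disconnection).**
- Bonds cut: C1′–C2′ and C5′–C6′ of ring B. In exchange, C2′–C5′ closes the four-membered ring of 8, and O(C2)–C6′ closes the lactone of 7.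
- Chromanone locants of 7: C4 = C7, C3 = C1′, C2 = C6′, O1 = oxygen on C2.
- Reason: ring B is not brought in as a ready-made nucleophile or acceptor, so neither labile bond at C7 is ever formed in an equilibrium.
- Gain: ring B with both quaternary carbons shrinks to a commercial C8 block, and the labile triad shrinks to a robust lactone with one stereocentre.
- Demand: two C–C bonds at hindered carbons must form in one flask. The tertiary enolate released in the first event must also survive the acidic C1′–H created at the same time.
- In one sentence: ring B is made by inserting the C3–C2 unit of 7 into a ring bond of 8. That sentence does not fit a route that couples two finished rings at C7.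

**7 to 6.** The C7–H and C1′–H bonds are cut, which restores the C3=C4 double bond of a coumarin. The stereochemical problem becomes facial selection on a rigid, planar, trisubstituted unsaturated lactone whose two β-substituents (fused arene, isopropyl) differ strongly in shape. The forward step must add hydride to C4 on one face only and must spare the lactone carbonyl, the ketone and the benzyl ethers.

**6 to 5.** The two O–CH2Ph bonds are cut. Protection must come before saturation, because a free hydroxyl peri to C4 could translactonise once the ring is saturated. The forward step must etherify two chelated, crowded phenols.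

**5 to 3 and 4.** The C5–C(=O) bond of ring A is cut. Only one ring carbon of 3 is unsubstituted, so regiochemistry is not an issue. The forward step needs a Lewis acid that the coumarin tolerates.

**3 to 1 and 2.** The C1–C7 bond and the lactone bond O(C2)–C6′ are cut. The most hindered aryl–carbon bond of the target is made by the innate nucleophilicity of the phloroglucinol, while C7 is still sp2. C7, its isopropyl group, C1′ and C6′ all come in one commercial keto ester. The forward step must lactonise through the hydroxyl next to the methyl group.

## Other disconnections considered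

**Alternative 1:** (the first that comes to mind) Cut C7–C1. The forward key step is a catalytic asymmetric Friedel–Crafts-type Michael addition of the acylphloroglucinol A1 to the alkylidene triketone A2, which is the Knoevenagel product of syncarpic acid A3.
- This plan is shorter, but it forms the stereocentre through the very bond whose retro-reaction racemises it, and in the presence of the acid or base that catalyses that retro-reaction. Any kinetic enantioselectivity therefore stands under thermodynamic erosion.
- The alkylidene carbon of A2 is flanked by two identical carbonyl groups. A chiral Lewis or Brønsted acid thus has two nearly equivalent binding modes that expose opposite faces.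
- The chosen plan sets C7 irreversibly by C–H bond formation, in a frame that cannot ionise.

**Alternative 2:** Cut C7–C1′. The forward key step is a stereoconvergent addition of A3 to the ortho-quinone methide A5, released from the racemic benzylic alcohol A4 under a chiral Brønsted acid.
- The idea is attractive because both enantiomers of A4 funnel through one planar species.
- A5 carries an α-branched alkyl group, so a 1,5-hydrogen shift from the isopropyl methine should drain it.
- Two different ortho hydroxyls and E/Z isomerism give several reactive geometries with opposite facial bias.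
- The acid needed for ionisation is also the agent expected to cyclodehydrate and racemise the adduct.
- The chosen plan needs no cationic or quinoid intermediate at C7.

**Alternative 3:** Cut the four C–CH3 bonds at C3′ and C5′. The forward key step is a dearomatising, exhaustive C-methylation of the unsymmetrical bis(phloroglucinyl)methane A6 under alkoxide conditions.
- The reaction type suits simple phloroglucinols, but here two such rings compete.
- O-methylation and methylation at the bridge-bearing carbon are further channels.
- C7 in A6 sits between two trihydroxyaryl groups and should be even more prone to scrambling than in the target.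
- An asymmetric entry to A6 would have to tell two very similar aryl groups apart.
- The chosen plan buys the four methyl groups already in place.

Key step: step 5

Assumption: the target is treated as the drawn enol tautomer of ring B (C2′ and C6′ exchange roles by tautomerism without affecting C7, which is S in this drawing), and the (S) antipode of the ligand in step 4 is taken to be the one that delivers hydride to the Si face of C4; should the sense be opposite, the equally available (R) antipode is used.

## Steps

**Step 1**
Reactants: 1 2-methylbenzene-1,3,5-triol; 2 ethyl 4-methyl-3-oxopentanoate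
Product: 3 5,7-dihydroxy-8-methyl-4-(propan-2-yl)-2H-chromen-2-one
Conditions: MeSO3H (solvent), 0 → 20 °C; ice water
Reagents that add atoms: none
Why: Pechmann condensation: a free ring carbon of the electron-rich triol attacks the protonated ketone of 2, then dehydration and lactonisation follow. Closure through the hydroxyl next to the methyl group is expected, because it leaves the peri C5–OH with a hydrogen rather than a methyl as its other neighbour, so that it can bend away from the C4 isopropyl group.

**Step 2**
Reactants: 3 5,7-dihydroxy-8-methyl-4-(propan-2-yl)-2H-chromen-2-one; 4 2-methylpropanoyl chloride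
Product: 5 5,7-dihydroxy-8-methyl-6-(2-methylpropanoyl)-4-(propan-2-yl)-2H-chromen-2-one
Conditions: AlCl3 (4 equiv), ClCH2CH2Cl–PhNO2, 70 °C; cold 1 M HCl
Reagents that add atoms: none
Why: Friedel–Crafts acylation (directly or by O-acylation and Fries rearrangement) at C6, the only unsubstituted ring carbon, which is activated by both flanking hydroxyls. The chelated ortho-hydroxy ketone that forms is deactivated, so the reaction should stop there.

**Step 3**
Reactants: 5 5,7-dihydroxy-8-methyl-6-(2-methylpropanoyl)-4-(propan-2-yl)-2H-chromen-2-one
Product: 6 5,7-bis(benzyloxy)-8-methyl-6-(2-methylpropanoyl)-4-(propan-2-yl)-2H-chromen-2-one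
Conditions: BnBr (3 equiv), K2CO3 (4 equiv), n-Bu4NI (cat.), DMF, 60 °C
Reagents that add atoms: benzyl bromide, BrCc1ccccc1
Why: Williamson ether synthesis on the two phenoxides; the ring is fully substituted, so C-benzylation has no site, and the coumarin lactone is stable to anhydrous carbonate. The ethers remove the acidic protons before step 5 and block translactonisation after step 4.

**Step 4**
Reactants: 6 5,7-bis(benzyloxy)-8-methyl-6-(2-methylpropanoyl)-4-(propan-2-yl)-2H-chromen-2-one
Product: 7 (4S)-5,7-bis(benzyloxy)-8-methyl-6-(2-methylpropanoyl)-4-(propan-2-yl)-3,4-dihydro-2H-chromen-2-one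
Conditions: Cu(OAc)2 (5 mol %), (S)-DTBM-SEGPHOS (5.5 mol %), (EtO)2MeSiH (1.5 equiv), t-BuOH (1.5 equiv), toluene, 0 → 20 °C
Reagents that add atoms: none
Why: Asymmetric conjugate reduction of a 4-substituted coumarin by a bisphosphine-ligated CuH, a known reaction class: the chiral ligand pocket distinguishes the flat fused arene from the isopropyl group and delivers hydride to the Si face of C4, which sets C7 as S. t-BuOH protonates the copper enolate and so limits 1,2-reduction of the lactone. The ketone, twisted between two benzyloxy groups and carrying an isopropyl group, should be too hindered to compete.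

**Step 5**
Reactants: 7 (4S)-5,7-bis(benzyloxy)-8-methyl-6-(2-methylpropanoyl)-4-(propan-2-yl)-3,4-dihydro-2H-chromen-2-one; 8 2,2,4,4-tetramethylcyclobutane-1,3-dione
Product: 13 2-[(1S)-1-[4,6-bis(benzyloxy)-2-hydroxy-3-methyl-5-(2-methylpropanoyl)phenyl]-2-methylpropyl]-3-hydroxy-4,4,6,6-tetramethylcyclohex-2-ene-1,5-dione, via lithium enolate 9 (not isolated), via cyclobutanolate 10 (not isolated), via bis-enolate 11 (not isolated), via acylketene 12 (not isolated)
Conditions: LiN(SiMe3)2 (2.3 equiv), THF, −78 °C; 8 (1.2 equiv), −78 → 20 °C; AcOH (3 equiv), −40 °C
Reagents that add atoms: none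
Why: Proposed new method: LiN(SiMe3)2 removes the C3–H of the aryl lactone, by far the most acidic and accessible C–H of 7 (the isopropyl ketone is twisted between two benzyloxy groups, is deprotonated much more slowly and its enolate has no electrophile within reach), and enolate 9 adds, anti to the C4 isopropyl group, to one of the two equivalent carbonyl groups of 8, which cannot be enolised and is activated by ring strain. The β-keto alkoxide 10 collapses by retro-Claisen cleavage of either equivalent ring bond, which makes C1′–C2′ permanent, releases the strain of the four-membered ring and unmasks C5′ as a tertiary enolate; the excess base takes the now acidic C1′–H, so that the tertiary enolate is preserved in bis-enolate 11 and is not spent on an internal proton transfer. Ring B then closes by attack of C5′ on the lactone carbonyl C6′, 6-(enolendo)-exo-trig if direct, 6-(enolendo)-exo-dig if the β-keto aryl ester enolate first loses its aryloxide by E1cB to give acylketene 12; the aryloxide is a good leaving group because it is para to the ketone, and the two CMe2 groups keep the chain folded (gem-dimethyl effect). Re-lactonisation and O-acylation of the enolate are reversible through 12, whereas C-acylation ends in the doubly stabilised ring B enolate, the only irreversible exit, so the manifold should drain to 13. The closest known reaction types are the nucleophile-induced ring opening of 8 to 2,2,4-trimethyl-3-oxopentanoyl derivatives, the base-induced growth of ketene dimers into cyclohexane-1,3,5-triones, the Dieckmann condensation and the Claisen cyclisation of polyketo esters; their combination as a two-carbon insertion of a lactone enolate into 8 is new. No new stereocentre remains: the transient C3 centre of 10 becomes the sp2 carbon C1′, and C7 (C4 of 7) carries no acidic hydrogen and no leaving group until the last event, so its configuration is carried over. The step needs cross- over self-condensation (secured by complete deprotonation of 7 before a non-enolisable partner is added), C- over O-acylation (secured by reversibility), and a short time at 20 °C followed by a cold, weakly acidic quench, so that the free aryloxide does not expel the ring B enolate from C7.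

**Step 6**
Reactants: 13 2-[(1S)-1-[4,6-bis(benzyloxy)-2-hydroxy-3-methyl-5-(2-methylpropanoyl)phenyl]-2-methylpropyl]-3-hydroxy-4,4,6,6-tetramethylcyclohex-2-ene-1,5-dione
Product: 14 2-[(1S)-1-[2,4,6-trihydroxy-3-methyl-5-(2-methylpropanoyl)phenyl]-2-methylpropyl]-3-hydroxy-4,4,6,6-tetramethylcyclohex-2-ene-1,5-dione (target)
Conditions: H2 (1 atm), 10% Pd/C, EtOAc, 20 °C
Reagents that add atoms: none
Why: Hydrogenolysis of two aryl benzyl ethers under neutral conditions; the tetrasubstituted enol of ring B, the hindered ring ketones and the hydrogen-bonded aryl ketone should be inert at one atmosphere. No acid or base is present, so neither retro-Michael channel at C7 nor cyclodehydration is opened.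

## Compound list

1 | 2-methylbenzene-1,3,5-triol | Cc1c(O)cc(O)cc1O | starting material
2 | ethyl 4-methyl-3-oxopentanoate | CCOC(=O)CC(=O)C(C)C | starting material
3 | 5,7-dihydroxy-8-methyl-4-(propan-2-yl)-2H-chromen-2-one | Cc1c(O)cc(O)c2c1OC(=O)C=C2C(C)C | intermediate
4 | 2-methylpropanoyl chloride | CC(C)C(=O)Cl | starting material
5 | 5,7-dihydroxy-8-methyl-6-(2-methylpropanoyl)-4-(propan-2-yl)-2H-chromen-2-one | Cc1c(O)c(C(=O)C(C)C)c(O)c2c1OC(=O)C=C2C(C)C | intermediate
6 | 5,7-bis(benzyloxy)-8-methyl-6-(2-methylpropanoyl)-4-(propan-2-yl)-2H-chromen-2-one | Cc1c(OCc3ccccc3)c(C(=O)C(C)C)c(OCc3ccccc3)c2c1OC(=O)C=C2C(C)C | intermediate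
7 | (4S)-5,7-bis(benzyloxy)-8-methyl-6-(2-methylpropanoyl)-4-(propan-2-yl)-3,4-dihydro-2H-chromen-2-one | Cc1c(OCc3ccccc3)c(C(=O)C(C)C)c(OCc3ccccc3)c2c1OC(=O)C[C@H]2C(C)C | intermediate
8 | 2,2,4,4-tetramethylcyclobutane-1,3-dione | CC1(C)C(=O)C(C)(C)C1=O | starting material
9 | lithium enolate of 7 (C2–O enolate, C4 unchanged), not isolated | [Li+].Cc1c(OCc3ccccc3)c(C(=O)C(C)C)c(OCc3ccccc3)c2c1OC([O-])=C[C@H]2C(C)C | intermediate
10 | lithium alkoxide of the 3,4-trans aldol adduct of 7 and 8 (3-(1-oxido-2,2,4,4-tetramethyl-3-oxocyclobutyl) lactone), not isolated | [Li+].Cc1c(OCc3ccccc3)c(C(=O)C(C)C)c(OCc3ccccc3)c2c1OC(=O)[C@H](C3([O-])C(C)(C)C(=O)C3(C)C)[C@H]2C(C)C | intermediate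
11 | dilithium bis-enolate of the 3-(2,2,4-trimethyl-3-oxopentanoyl) lactone, not isolated | [Li+].[Li+].Cc1c(OCc3ccccc3)c(C(=O)C(C)C)c(OCc3ccccc3)c2c1OC([O-])=C(C(=O)C(C)(C)C([O-])=C(C)C)[C@H]2C(C)C | intermediate
12 | ring-opened acylketene carrying the lithium aryloxide and the lithium tertiary enolate, not isolated | [Li+].[Li+].Cc1c(OCc2ccccc2)c(C(=O)C(C)C)c(OCc2ccccc2)c([C@@H](C(=C=O)C(=O)C(C)(C)C([O-])=C(C)C)C(C)C)c1[O-] | intermediate
13 | 2-[(1S)-1-[4,6-bis(benzyloxy)-2-hydroxy-3-methyl-5-(2-methylpropanoyl)phenyl]-2-methylpropyl]-3-hydroxy-4,4,6,6-tetramethylcyclohex-2-ene-1,5-dione | Cc1c(OCc2ccccc2)c(C(=O)C(C)C)c(OCc2ccccc2)c([C@@H](C2=C(O)C(C)(C)C(=O)C(C)(C)C2=O)C(C)C)c1O | intermediate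
14 | 2-[(1S)-1-[2,4,6-trihydroxy-3-methyl-5-(2-methylpropanoyl)phenyl]-2-methylpropyl]-3-hydroxy-4,4,6,6-tetramethylcyclohex-2-ene-1,5-dione | Cc1c(O)c(C(=O)C(C)C)c(O)c([C@@H](C2=C(O)C(C)(C)C(=O)C(C)(C)C2=O)C(C)C)c1O | target

## Step count and least certain steps

Total step count: 6. Longest linear sequence: 6 (1 → 3 → 5 → 6 → 7 → 13 → 14).

**Step 5 (key step, proposed new method).** Five processes are the most likely to go wrong.
- Internal proton transfer from C1′–H to the tertiary enolate may run faster than deprotonation by the external base or ring closure. The sequence would then stall at a stabilised monoanion.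
- The lactone enolate may fragment by E1cB before it meets 8, followed by capture by the amide base or self-condensation.
- The β-branched enolate may add only sluggishly to a carbonyl flanked by two quaternary carbons.
- O-acylation may turn out not to be reversible enough.
- Aryloxide-assisted ionisation at C7 during the warm phase may erode the enantiomeric purity.

The fallback uses known chemistry, sets out from 7 and 8 and comes back at 13. It forms the bond to the tertiary carbon first, by an aldol addition, and closes the ring through the methylene carbon C1′, so the acid–base mismatch does not arise. Methanolysis of 8 (NaOMe cat., MeOH) gives methyl 2,2,4-trimethyl-3-oxopentanoate F1. i-Bu2AlH (1 equiv, toluene, −78 °C) takes 7 to the lactol 1-[(4S)-5,7-bis(benzyloxy)-2-hydroxy-8-methyl-4-(propan-2-yl)-3,4-dihydro-2H-chromen-6-yl]-2-methylpropan-1-one F2. The lithium enolate of F1 (LiN(i-Pr)2, THF, −78 °C, 2.2 equiv) adds to the open hydroxy aldehyde form of F2 and is quenched cold, which gives methyl (7S)-7-[4,6-bis(benzyloxy)-2-hydroxy-3-methyl-5-(2-methylpropanoyl)phenyl]-5-hydroxy-2,2,4,4,8-pentamethyl-3-oxononanoate F3 as a mixture of carbinol epimers. Dess–Martin periodinane oxidises the carbinol to methyl (7S)-7-[4,6-bis(benzyloxy)-2-hydroxy-3-methyl-5-(2-methylpropanoyl)phenyl]-2,2,4,4,8-pentamethyl-3,5-dioxononanoate F4. KOt-Bu (THF, 0 °C) then effects a classical Dieckmann closure of C1′ onto the methyl ester to give 13.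

**Step 4.** Hydride transfer may be slow, or the facial selectivity poor, because the C5 benzyloxy group crowds C4. Over-reduction of the activated lactone carbonyl is a second risk. The fallback replaces catalyst control by resolution, sets out from 6 and comes back at 7. An achiral, less encumbered catalyst (Cu(OAc)2, 1,2-bis(diphenylphosphino)benzene, (EtO)2MeSiH, t-BuOH) gives racemic 5,7-bis(benzyloxy)-8-methyl-6-(2-methylpropanoyl)-4-(propan-2-yl)-3,4-dihydro-2H-chromen-2-one F5. Aminolysis of the activated lactone with (R)-1-phenylethylamine (THF, 20–40 °C) gives two diastereomeric amides. These are (3S)-3-[4,6-bis(benzyloxy)-2-hydroxy-3-methyl-5-(2-methylpropanoyl)phenyl]-4-methyl-N-[(1R)-1-phenylethyl]pentanamide F6 and its (3R) diastereomer F7, which are separated by crystallisation or chromatography. Acid-induced relactonisation of F6 (p-TsOH, toluene, reflux), helped by the crowded ortho substitution, returns 7.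

**Step 1.** Lactonisation may go through the other ortho hydroxyl and place the methyl group at C6 of the coumarin. The position of the lactone oxygen is erased in step 5, so this selectivity concerns the identity of the intermediates and not of the target. The fallback reverses the order of the two ring A substitutions, sets out from 1 and 4 and comes back at 5. Friedel–Crafts acylation of 1 with 4 (AlCl3) gives 1-(2,4,6-trihydroxy-3-methylphenyl)-2-methylpropan-1-one F8. Its single free ring carbon is flanked by one hydroxyl that is chelated and crowded by the ketone and by one that is para to the ketone and free. Pechmann condensation of F8 with 2 should then close through the free hydroxyl and give 5 directly.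

**Step 3.** Etherification of the C5 hydroxyl may stay incomplete, because it is hydrogen-bonded to the ketone and wedged between the ketone and the C4 isopropyl group. The fallback protects before the ketone is present, sets out from 3 and comes back at 6. Benzylation of 3 (BnBr, K2CO3, DMF) gives 5,7-bis(benzyloxy)-8-methyl-4-(propan-2-yl)-2H-chromen-2-one F9. F9 is then acylated at its only free ring carbon with the mixed anhydride from 2-methylpropanoic acid and (CF3CO)2O (H3PO4 cat., 20 °C), a Friedel–Crafts variant mild enough for aryl benzyl ethers.

**Step 6.** Hydrogenolysis of the two crowded ethers may be slow. Long contact times invite partial reduction of the aryl ketone and slow loss of configurational purity on the catalyst support. The fallback sets out from 13 and comes back at 14. It exchanges reductive cleavage for chelation-assisted Lewis acid cleavage with a cation scavenger (BCl3, pentamethylbenzene, CH2Cl2, −78 °C, cold methanol quench), which uses the ketone flanked by both ethers as an anchor. It makes no new compound (F0).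

## Further compounds

F1 | step 5 | methyl 2,2,4-trimethyl-3-oxopentanoate | COC(=O)C(C)(C)C(=O)C(C)C
F2 | step 5 | 1-[(4S)-5,7-bis(benzyloxy)-2-hydroxy-8-methyl-4-(propan-2-yl)-3,4-dihydro-2H-chromen-6-yl]-2-methylpropan-1-one (lactol, both anomers) | Cc1c(OCc3ccccc3)c(C(=O)C(C)C)c(OCc3ccccc3)c2c1OC(O)C[C@H]2C(C)C
F3 | step 5 | methyl (7S)-7-[4,6-bis(benzyloxy)-2-hydroxy-3-methyl-5-(2-methylpropanoyl)phenyl]-5-hydroxy-2,2,4,4,8-pentamethyl-3-oxononanoate (both C5 epimers) | Cc1c(OCc2ccccc2)c(C(=O)C(C)C)c(OCc2ccccc2)c([C@@H](CC(O)C(C)(C)C(=O)C(C)(C)C(=O)OC)C(C)C)c1O
F4 | step 5 | methyl (7S)-7-[4,6-bis(benzyloxy)-2-hydroxy-3-methyl-5-(2-methylpropanoyl)phenyl]-2,2,4,4,8-pentamethyl-3,5-dioxononanoate | Cc1c(OCc2ccccc2)c(C(=O)C(C)C)c(OCc2ccccc2)c([C@@H](CC(=O)C(C)(C)C(=O)C(C)(C)C(=O)OC)C(C)C)c1O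
F5 | step 4 | racemic 5,7-bis(benzyloxy)-8-methyl-6-(2-methylpropanoyl)-4-(propan-2-yl)-3,4-dihydro-2H-chromen-2-one | Cc1c(OCc3ccccc3)c(C(=O)C(C)C)c(OCc3ccccc3)c2c1OC(=O)CC2C(C)C
F6 | step 4 | (3S)-3-[4,6-bis(benzyloxy)-2-hydroxy-3-methyl-5-(2-methylpropanoyl)phenyl]-4-methyl-N-[(1R)-1-phenylethyl]pentanamide | Cc1c(OCc2ccccc2)c(C(=O)C(C)C)c(OCc2ccccc2)c([C@@H](CC(=O)N[C@H](C)c2ccccc2)C(C)C)c1O
F7 | step 4 | (3R)-3-[4,6-bis(benzyloxy)-2-hydroxy-3-methyl-5-(2-methylpropanoyl)phenyl]-4-methyl-N-[(1R)-1-phenylethyl]pentanamide | Cc1c(OCc2ccccc2)c(C(=O)C(C)C)c(OCc2ccccc2)c([C@H](CC(=O)N[C@H](C)c2ccccc2)C(C)C)c1O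
F8 | step 1 | 1-(2,4,6-trihydroxy-3-methylphenyl)-2-methylpropan-1-one | Cc1c(O)cc(O)c(C(=O)C(C)C)c1O
F9 | step 3 | 5,7-bis(benzyloxy)-8-methyl-4-(propan-2-yl)-2H-chromen-2-one | Cc1c(OCc3ccccc3)cc(OCc3ccccc3)c2c1OC(=O)C=C2C(C)C
F0 | step 6 | none | none
A1 | alternative 1 | 1-(2,4,6-trihydroxy-3-methylphenyl)-2-methylpropan-1-one | Cc1c(O)cc(O)c(C(=O)C(C)C)c1O
A2 | alternative 1 | 2,2,4,4-tetramethyl-6-(2-methylpropylidene)cyclohexane-1,3,5-trione | CC(C)C=C1C(=O)C(C)(C)C(=O)C(C)(C)C1=O
A3 | alternative 1 | syncarpic acid (2,2,4,4-tetramethylcyclohexane-1,3,5-trione) | CC1(C)C(=O)CC(=O)C(C)(C)C1=O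
A4 | alternative 2 | racemic 1-[2,4,6-trihydroxy-3-(1-hydroxy-2-methylpropyl)-5-methylphenyl]-2-methylpropan-1-one | Cc1c(O)c(C(=O)C(C)C)c(O)c(C(O)C(C)C)c1O
A5 | alternative 2 | 3,5-dihydroxy-2-methyl-4-(2-methylpropanoyl)-6-(2-methylpropylidene)cyclohexa-2,4-dien-1-one (ortho-quinone methide, geometry open) | O=C1C(C)=C(O)C(C(=O)C(C)C)=C(O)C1=CC(C)C
A6 | alternative 3 | 1-[2,4,6-trihydroxy-3-methyl-5-[2-methyl-1-(2,4,6-trihydroxyphenyl)propyl]phenyl]-2-methylpropan-1-one, enantiomer with the spatial arrangement of the target | Cc1c(O)c(C(=O)C(C)C)c(O)c([C@@H](c2c(O)cc(O)cc2O)C(C)C)c1O
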